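I was asked which of these flasks would hold the highest G at its final reading, and I left this note for the bench.

| flask | L | X | temperature | remark | time |
|---|---|---|---|---|---|
| alder | 0.70 M | 1.54 M | −24 °C | run made earlier |  |
| birch | 2.8 M | 1.54 M | 1 °C | run made earlier |  |
| Monday's | 1.4 M | 1.54 M | 10 °C |  | 20 h |
| Thursday's | 1.4 M | 1.54 M | −5 °C |  | 20 h |
| Sunday's | 1.4 M | 1.54 M | −20 °C |  | 20 h |
| Wednesday's | 1.4 M | 1.54 M | −35 °C |  | 20 h |

| run | time / h | G / % | L / % |
|---|---|---|---|
| alder | 15.0 | 4.8 | 17.4 |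
| alder | 25.0 | 15.8 | 6.4 |
| alder | 30.0 | 16.8 | 3.2 |
| alder | 60.0 | 33.2 | 0 |
| alder | 72.0 | 38.8 | 0.5 |
| birch | 2.00 | 24.7 | 1.0 |
| birch | 3.00 | 35.1 | 1.0 |
| birch | 5.00 | 40.2 | 1.1 |
| birch | 8.00 | 40.6 | 0 |
| birch | 10.0 | 40.7 | 0 |
| birch | 15.0 | 39.2 | 0 |
| birch | 25.0 | 36.2 | 1.1 |

(each reading ± 1 percentage point)

- the flask with the highest amount of G, in percent of the L charged ("all alike" if they lie within 1.5 percentage points) (Monday's / Thursday's / Sunday's / Wednesday's / all alike)
- final G, as a percentage of the L charged, in Monday's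
- final G, as a percentage of the L charged, in Thursday's
- final G, as a percentage of the L charged, in Sunday's
- final G, as a percentage of the L charged, in Wednesday's

- the analysis behind the earlier runs scatters by 1 percentage point, standard deviation

In the alder run, 80.0% of the L charged stood at 30.0 h as neither L nor G, so G was coming slowly from a form the analysis did not show. In the birch run G read 40.7% at 10.0 h and 36.2% at 25.0 h. I reckoned that small sag apart from the large rise. The fractional loss of G per hour past its plateau, a first-order loss, read 0.00781 h⁻¹, and I called this the fade constant. It rests on two scattered readings at one temperature. Over 20 h it takes off 15.6% of the G at 1 °C, so I treated fade there as a correction to the yield.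

The birch run had reached its plateau by about 5.00 h, sooner than 20 h, so I expected Thursday's, at −5 °C, to finish its making with time to spare. I took fade to slow with cold, which would keep Thursday's correction under that figure. I expected Sunday's to be still rising, and Wednesday's, colder than alder, to stay below the 15.8% that alder showed at 25.0 h. Monday's, at 10 °C, I took to fade faster than birch. So I committed to Thursday's.

The forecast named Thursday's, with 27%, 45%, 18% and 0.5% for Monday's, Thursday's, Sunday's and Wednesday's, and said of Thursday's “conversion complete, little loss”. The simulation gave 37.9%, 60.6%, 19.2% and 0.162% in that order, so Thursday's held the highest G.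

    2 Q → J (k = 1.60 × 10⁻⁵ L mol⁻¹ s⁻¹, Ea = 59.0 kJ mol⁻¹)
    G → D (k = 5.30 × 10⁻⁸ s⁻¹, Ea = 100 kJ mol⁻¹)
    Z + Q → G (k = 2.30 × 10⁻⁵ L mol⁻¹ s⁻¹, Ea = 55.0 kJ mol⁻¹)
    L → Z (k = 5.80 × 10⁻⁵ s⁻¹, Ea = 85.0 kJ mol⁻¹)
    X → Q (k = 7.40 × 10⁻⁶ s⁻¹, Ea = 90.0 kJ mol⁻¹)
    G ⇌ E (K = 1.20, k = 7.30 × 10⁻⁶ s⁻¹, Ea = 83.0 kJ mol⁻¹, ΔH = −81.0 kJ mol⁻¹)
    (constants at −20 °C)

Monday's G went from 50.4% at 10.0 h to 37.9% at 20.0 h, a fade constant of 0.0286 h⁻¹, which is 3.66 times the birch reading. Thursday's G went from 60.6% at 20.0 h to 41.2% at 200 h, a net fade constant of 0.00215 h⁻¹, which is lower than the birch reading, at 0.275 times it.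

Readings and results stem from a simulated flask with made-up constants, and the scatter is random.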